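**Plan**

- Retrosynthesis: the C14–C15 and C15′–C14′ bonds on either side of the central C15=C15′ ethene are cut first, giving a furanoid trienyl iodide, a tin/boron ethene and an iododienol. The iodide is then cut at C11=C12 (olefination), the dihydrofuran at O–C8 (back to a 5-hydroxy allene), the allene goes back to an alkynyl oxirane, and the C8–C9 bond is cut (Sonogashira).
- Forward: the cyclohexane comes from ketoisophorone; the dihydrofuran, the only ring closed in the route, arises by gold-catalysed O5→C8 closure. The chain is then joined at C11=C12, and last at C14–C15 followed by C15′–C14′ in one flask.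
- Stereochemistry: C3 from yeast and hydride reduction (actinol); C5 from a Sharpless epoxidation; C8 by transfer from the allene axis set in the SN2′ hydride opening. The 9Z bond comes from hydroalumination–iodination of but-2-yn-1-ol, the E bonds from carboalumination, olefinations and the (E)-ethene reagent.
- Enabling feature: C9 to C10′ is an unbroken sp2 hexaene whose middle is an unsubstituted C15=C15′ ethene between the methyl-bearing C13 and C13′ halves; it sits next to an acid-labile 2,5-dihydrofuran (O, C5, C6, C7, C8) fused to the cyclohexane, so a mild, non-acidic sp2–sp2 coupling at both ends of that ethene is the natural last step.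

Key step: step 24

Remark: positions are given in carotenoid numbering (ring C1–C6, chain C7–C15, primed numbers from the alcohol end). The axis of allene 17 is stated in its name and by the tag on the central allene carbon of its SMILES.

**Route**

Step 1
Reactants: 1 ketoisophorone
Product: 2 (6R)-2,2,6-trimethylcyclohexane-1,4-dione
Conditions: baker's yeast (Saccharomyces cerevisiae), sucrose, H2O, 30 °C
Reagents that add atoms: none
Why: Biocatalytic ene-reductase reduction of the enedione C=C by fermenting yeast, a known asymmetric conjugate reduction that should set the methyl-bearing carbon as 6R.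

Step 2
Reactants: 2 (6R)-2,2,6-trimethylcyclohexane-1,4-dione
Product: 3 (4R,6R)-4-hydroxy-2,2,6-trimethylcyclohexan-1-one (actinol)
Conditions: LiBH(s-Bu)3 (1.05 equiv), THF, −78 °C; H2O quench
Reagents that add atoms: none
Why: Bulky-hydride ketone reduction: only the C4 carbonyl between two methylenes is accessible, and equatorial attack enforced by the axial C2 methyl should give the axial 4R alcohol trans to the C6 methyl.

Step 3
Reactants: 3 (4R,6R)-4-hydroxy-2,2,6-trimethylcyclohexan-1-one
Product: 4 (4R,6R)-4-(tert-butyldimethylsilyloxy)-2,2,6-trimethylcyclohexan-1-one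
Conditions: TBSCl, imidazole, DMF, 25 °C
Reagents that add atoms: tert-butyldimethylsilyl chloride CC(C)(C)[Si](C)(C)Cl
Why: Standard imidazole-promoted silylation of a secondary alcohol, giving an ether that survives every step up to fluoride cleavage.

Step 4
Reactants: 4 (4R,6R)-4-(tert-butyldimethylsilyloxy)-2,2,6-trimethylcyclohexan-1-one
Product: 6 (4R)-4-(tert-butyldimethylsilyloxy)-2,6,6-trimethylcyclohex-1-en-1-yl trifluoromethanesulfonate, via lithium enolate 5 (not isolated)
Conditions: LiN(i-Pr)2, THF, −78 to 0 °C; then PhNTf2, −78 to 25 °C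
Reagents that add atoms: N-phenylbis(trifluoromethanesulfonimide) O=S(=O)(N(c1ccccc1)S(=O)(=O)C(F)(F)F)C(F)(F)F
Why: Enolisation at the only α-CH followed by O-triflation (vinyl triflate synthesis); the methyl-bearing centre is erased on purpose and the silyloxy carbon is untouched.

Step 5
Reactants: 6 (4R)-4-(tert-butyldimethylsilyloxy)-2,6,6-trimethylcyclohex-1-en-1-yl trifluoromethanesulfonate
Product: 7 methyl (4R)-4-(tert-butyldimethylsilyloxy)-2,6,6-trimethylcyclohex-1-ene-1-carboxylate
Conditions: Pd(OAc)2 (5 mol %), PPh3, CO (1 atm), Et3N, MeOH–DMF, 50 °C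
Reagents that add atoms: carbon monoxide [C-]#[O+]; methanol CO
Why: Palladium-catalysed methoxycarbonylation of a vinyl triflate (oxidative addition, CO insertion, methanolysis) installs C7 on the tetrasubstituted alkene.

Step 6
Reactants: 7 methyl (4R)-4-(tert-butyldimethylsilyloxy)-2,6,6-trimethylcyclohex-1-ene-1-carboxylate
Product: 8 [(4R)-4-(tert-butyldimethylsilyloxy)-2,6,6-trimethylcyclohex-1-en-1-yl]methanol
Conditions: i-Bu2AlH, CH2Cl2, −78 to 0 °C; Rochelle salt
Reagents that add atoms: none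
Why: 1,2-Reduction of an α,β-unsaturated ester by i-Bu2AlH gives the allylic alcohol needed to direct the epoxidation.

Step 7
Reactants: 8 [(4R)-4-(tert-butyldimethylsilyloxy)-2,6,6-trimethylcyclohex-1-en-1-yl]methanol
Product: 9 [(1R,4S,6R)-4-(tert-butyldimethylsilyloxy)-2,2,6-trimethyl-7-oxabicyclo[4.1.0]heptan-1-yl]methanol
Conditions: Ti(Oi-Pr)4, D-(−)-diethyl tartrate, t-BuOOH, 4 Å sieves, CH2Cl2, −20 °C
Reagents that add atoms: tert-butyl hydroperoxide CC(C)(C)OO
Why: Sharpless asymmetric epoxidation: the titanium D-tartrate complex bound to the allylic hydroxyl delivers oxygen to the alkene face anti to the C3 silyloxy group, so reagent control sets C5 as R and C6 with it.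

Step 8
Reactants: 9 [(1R,4S,6R)-4-(tert-butyldimethylsilyloxy)-2,2,6-trimethyl-7-oxabicyclo[4.1.0]heptan-1-yl]methanol
Product: 10 (1S,4S,6R)-4-(tert-butyldimethylsilyloxy)-2,2,6-trimethyl-7-oxabicyclo[4.1.0]heptane-1-carbaldehyde
Conditions: Dess–Martin periodinane, NaHCO3, CH2Cl2, 0 to 25 °C
Reagents that add atoms: none
Why: Dess–Martin oxidation of a primary alcohol under bicarbonate buffer spares the oxirane, and the aldehyde has no α-hydrogen to epimerise.

Step 9
Reactants: 10 (1S,4S,6R)-4-(tert-butyldimethylsilyloxy)-2,2,6-trimethyl-7-oxabicyclo[4.1.0]heptane-1-carbaldehyde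
Product: 11 (1R,4S,6R)-4-(tert-butyldimethylsilyloxy)-1-ethynyl-2,2,6-trimethyl-7-oxabicyclo[4.1.0]heptane
Conditions: dimethyl (1-diazo-2-oxopropyl)phosphonate, K2CO3, MeOH, 0 to 25 °C
Reagents that add atoms: dimethyl (1-diazo-2-oxopropyl)phosphonate COP(=O)(OC)C(=[N+]=[N-])C(C)=O
Why: Ohira–Bestmann (Seyferth–Gilbert) homologation of a non-enolisable aldehyde gives the terminal alkyne (C7≡C8) under mild carbonate conditions that leave the oxirane and silyl ether intact.

Step 10
Reactants: 12 but-2-yn-1-ol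
Product: 14 (Z)-3-iodobut-2-en-1-ol, via cyclic alkenylaluminate 13 (not isolated)
Conditions: NaAlH2(OCH2CH2OMe)2, THF, 0 to 25 °C; then I2, −78 °C
Reagents that add atoms: iodine II
Why: Hydroxyl-directed trans-hydroalumination of a propargylic alcohol places aluminium on C3 in a five-membered alkoxyaluminate, and iodinolysis with retention gives the Z iodide that will become the 9Z bond.

Step 11
Reactants: 14 (Z)-3-iodobut-2-en-1-ol
Product: 15 (Z)-tert-butyl[(3-iodobut-2-en-1-yl)oxy]dimethylsilane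
Conditions: TBSCl, imidazole, CH2Cl2, 25 °C
Reagents that add atoms: tert-butyldimethylsilyl chloride CC(C)(C)[Si](C)(C)Cl
Why: Silylation masks the C11 hydroxyl so that it cannot direct hydride or add to the allene in steps 13 and 14.

Step 12
Reactants: 11 (1R,4S,6R)-4-(tert-butyldimethylsilyloxy)-1-ethynyl-2,2,6-trimethyl-7-oxabicyclo[4.1.0]heptane; 15 (Z)-tert-butyl[(3-iodobut-2-en-1-yl)oxy]dimethylsilane
Product: 16 tert-butyl{[(2Z)-5-[(1R,4S,6R)-4-(tert-butyldimethylsilyloxy)-2,2,6-trimethyl-7-oxabicyclo[4.1.0]heptan-1-yl]-3-methylpent-2-en-4-yn-1-yl]oxy}dimethylsilane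
Conditions: Pd(PPh3)4 (5 mol %), CuI (10 mol %), i-Pr2NH, THF, 25 °C
Reagents that add atoms: none
Why: Sonogashira coupling of a terminal alkyne with a vinyl iodide forms C8–C9 with retention of the Z geometry, and the tetrasubstituted oxirane is inert to zerovalent palladium at room temperature.

Step 13
Reactants: 16 epoxy enyne
Product: 17 (1R,5S)-5-(tert-butyldimethylsilyloxy)-2-[(3Z)-5-(tert-butyldimethylsilyloxy)-3-methylpenta-1,3-dien-1-ylidene]-1,3,3-trimethylcyclohexan-1-ol with the (R) allene axis, the (3S,5R,6R)-allenol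
Conditions: i-Bu2AlH (3 equiv), CH2Cl2, −78 to 0 °C; Rochelle salt
Reagents that add atoms: none
Why: SN2′ hydride opening of an alkynyl oxirane: the alane bound to the oxirane oxygen passes hydride to C8 on the oxygen face while C6–O breaks, so O5 stays 5R and the (6R) axis with the C8 hydrogen syn to the C5 hydroxyl should result, the outcome documented for allenic 5-hydroxy end groups of this ring type.

Step 14
Reactants: 17 (3S,5R,6R)-allenol
Product: 18 (2S,6S,7aR)-6-(tert-butyldimethylsilyloxy)-2-[(2Z)-4-(tert-butyldimethylsilyloxy)but-2-en-2-yl]-4,4,7a-trimethyl-2,4,5,6,7,7a-hexahydro-1-benzofuran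
Conditions: AuCl3 (2–5 mol %), THF, 0 to 25 °C, dark; Et3N quench
Reagents that add atoms: none
Why: Gold-catalysed 5-endo cycloisomerisation of an α-hydroxyallene: O5 adds to C8 anti to trivalent gold bound at C7=C8 and protodeauration frees C7–H, so the (6R) axis is transferred to the 8S centre (chain cis to the C5 methyl), with THF tempering the Lewis acidity that could ionise C8–O.

Step 15
Reactants: 18 bis-silyl furanoid
Product: 19 (2S,6S,7aR)-2-[(2Z)-4-hydroxybut-2-en-2-yl]-4,4,7a-trimethyl-2,4,5,6,7,7a-hexahydro-1-benzofuran-6-ol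
Conditions: n-Bu4NF, THF, 25 °C
Reagents that add atoms: none
Why: Fluoride cleavage of both silyl ethers in a basic medium leaves the acid-labile dihydrofuran and its C8 centre untouched.

Step 16
Reactants: 19 furanoid diol
Product: 20 (2Z)-3-[(2S,6S,7aR)-6-hydroxy-4,4,7a-trimethyl-2,4,5,6,7,7a-hexahydro-1-benzofuran-2-yl]but-2-enal
Conditions: MnO2 (activated, excess), CH2Cl2, 25 °C, dark
Reagents that add atoms: none
Why: MnO2 oxidises the primary allylic alcohol chemoselectively, the saturated secondary C3 alcohol is inert, and the neutral heterogeneous conditions should keep the Z geometry.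

Step 17
Reactants: 21 propargyl alcohol
Product: 23 (E)-3-iodo-2-methylprop-2-en-1-ol, via alkenylalane 22 (not isolated)
Conditions: AlMe3 (3 equiv), Cp2ZrCl2 (0.25 equiv), CH2Cl2, 0 to 25 °C; then I2, THF, −30 °C
Reagents that add atoms: trimethylaluminium C[Al](C)C; iodine II
Why: Negishi zirconium-catalysed carboalumination adds methyl and aluminium syn across the alkyne with aluminium at the terminus, and iodinolysis with retention gives the E iodide.

Step 18
Reactants: 23 (E)-3-iodo-2-methylprop-2-en-1-ol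
Product: 24 (E)-3-bromo-1-iodo-2-methylprop-1-ene
Conditions: CBr4, PPh3, CH2Cl2, 0 °C
Reagents that add atoms: carbon tetrabromide BrC(Br)(Br)Br
Why: Appel bromination converts the primary allylic alcohol into the bromide under neutral conditions without touching the vinyl iodide.

Step 19
Reactants: 24 (E)-3-bromo-1-iodo-2-methylprop-1-ene
Product: 25 diethyl (E)-(3-iodo-2-methylallyl)phosphonate
Conditions: P(OEt)3, neat, 90 °C
Reagents that add atoms: triethyl phosphite CCOP(OCC)OCC
Why: Michaelis–Arbuzov reaction of the allylic bromide is fast at moderate temperature, and the vinyl iodide does not react with the phosphite.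

Step 20
Reactants: 20 furanoid (Z)-enal; 25 diethyl (E)-(3-iodo-2-methylallyl)phosphonate
Product: 27 (2S,6S,7aR)-2-[(2Z,4E,6E)-7-iodo-6-methylhepta-2,4,6-trien-2-yl]-4,4,7a-trimethyl-2,4,5,6,7,7a-hexahydro-1-benzofuran-6-ol, via phosphonate sodium salt 26 (not isolated)
Conditions: 25 (2.5 equiv), NaN(SiMe3)2 (2.4 equiv), THF, −78 °C; then 20, −78 to 0 °C, dark
Reagents that add atoms: none
Why: Horner–Wadsworth–Emmons olefination with an allylic phosphonate anion should form C11=C12 as the E isomer, the excess anion covering the free C3 hydroxyl and the low-temperature addition to the aldehyde outrunning γ-deprotonation, so the 9Z bond, C8 and the E vinyl iodide are kept.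

Step 21
Reactants: 23 (E)-3-iodo-2-methylprop-2-en-1-ol
Product: 29 ethyl (2E,4E)-5-iodo-4-methylpenta-2,4-dienoate, via iodoenal 28 (not isolated)
Conditions: MnO2, Ph3P=CHCO2Et, CH2Cl2, 25 °C
Reagents that add atoms: ethyl (triphenylphosphoranylidene)acetate CCOC(=O)C=P(c1ccccc1)(c1ccccc1)c1ccccc1
Why: Tandem MnO2 oxidation–Wittig olefination traps the volatile iodoenal as it forms, and the stabilised ylide should give the E enoate.

Step 22
Reactants: 29 ethyl (2E,4E)-5-iodo-4-methylpenta-2,4-dienoate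
Product: 30 (2E,4E)-5-iodo-4-methylpenta-2,4-dien-1-ol
Conditions: i-Bu2AlH, CH2Cl2, −78 °C; Rochelle salt
Reagents that add atoms: none
Why: 1,2-Reduction of the dienoate by i-Bu2AlH gives the allylic alcohol and leaves the vinyl iodide and both E alkenes unchanged.

Step 23
Reactants: 31 (E)-1,2-bis(tributylstannyl)ethene
Product: 33 (E)-2-(tributylstannyl)vinylboronic acid pinacol ester, via stannylvinyllithium 32 (not isolated)
Conditions: n-BuLi (1.0 equiv), THF, −78 °C; then i-PrOBpin, −78 to 25 °C; aq NH4Cl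
Reagents that add atoms: 2-isopropoxy-4,4,5,5-tetramethyl-1,3,2-dioxaborolane CC(C)OB1OC(C)(C)C(C)(C)O1
Why: Tin–lithium exchange of one stannyl group proceeds with retention of the E geometry, and the vinyllithium is trapped by the isopropoxyboronate to give the tin/boron ethene.

Step 24
Reactants: 27 furanoid (9Z,11E,13E)-trienyl iodide; 33 (E)-2-(tributylstannyl)vinylboronic acid pinacol ester; 30 (2E,4E)-5-iodo-4-methylpenta-2,4-dien-1-ol
Product: 35 (2S,6S,7aR)-2-[(2Z,4E,6E,8E,10E,12E)-14-hydroxy-6,11-dimethyltetradeca-2,4,6,8,10,12-hexaen-2-yl]-4,4,7a-trimethyl-2,4,5,6,7,7a-hexahydro-1-benzofuran-6-ol, via tetraenyl pinacol boronate 34 (not isolated)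
Conditions: Pd2(dba)3 (5 mol %), AsPh3 (40 mol %), 33 (1.05 equiv), degassed DMF–THF, 25 °C, dark; then 30 (1.2 equiv), degassed aq K3PO4, 25 to 40 °C; chromatography on Et3N-washed silica in the dark
Reagents that add atoms: none
Why: Zerovalent palladium inserts into the C14–I bond of 27, the stannyl terminus of 33 transmetalates and reductive elimination forms C14–C15 while the base-free boronate stays inert; once phosphate and water are added the same catalyst inserts into the C–I bond of 30, the now activated boronate of 34 transmetalates and reductive elimination forms C15′–C14′. The closest known reaction type is the one-pot Stille then Suzuki–Miyaura polyene assembly with (E)-2-stannylvinylboronate linchpins. No ring is closed and no stereocentre is created. The step needs tin to react before boron, which is secured by withholding base until 27 is consumed, and retention at every alkene, which is secured by the stereoretentive oxidative addition, transmetalation and reductive elimination of sp2 partners, so the 9Z bond and the five E bonds are those built into 27, 33 and 30. The medium is neutral and then basic, so the acid-labile dihydrofuran and its C8 centre are not ionised, and both free hydroxyls are tolerated.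

**Compound list**

1 | ketoisophorone (2,6,6-trimethylcyclohex-2-ene-1,4-dione) | CC1=CC(=O)CC(C)(C)C1=O | starting material
2 | (6R)-2,2,6-trimethylcyclohexane-1,4-dione | C[C@@H]1CC(=O)CC(C)(C)C1=O | intermediate
3 | (4R,6R)-4-hydroxy-2,2,6-trimethylcyclohexan-1-one (actinol) | C[C@@H]1C[C@@H](O)CC(C)(C)C1=O | intermediate
4 | (4R,6R)-4-(tert-butyldimethylsilyloxy)-2,2,6-trimethylcyclohexan-1-one | C[C@@H]1C[C@@H](O[Si](C)(C)C(C)(C)C)CC(C)(C)C1=O | intermediate
5 | lithium (4R)-4-(tert-butyldimethylsilyloxy)-2,6,6-trimethylcyclohex-1-en-1-olate | [Li+].CC1=C([O-])C(C)(C)C[C@H](O[Si](C)(C)C(C)(C)C)C1 | intermediate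
6 | (4R)-4-(tert-butyldimethylsilyloxy)-2,6,6-trimethylcyclohex-1-en-1-yl trifluoromethanesulfonate | CC1=C(OS(=O)(=O)C(F)(F)F)C(C)(C)C[C@H](O[Si](C)(C)C(C)(C)C)C1 | intermediate
7 | methyl (4R)-4-(tert-butyldimethylsilyloxy)-2,6,6-trimethylcyclohex-1-ene-1-carboxylate | COC(=O)C1=C(C)C[C@@H](O[Si](C)(C)C(C)(C)C)CC1(C)C | intermediate
8 | [(4R)-4-(tert-butyldimethylsilyloxy)-2,6,6-trimethylcyclohex-1-en-1-yl]methanol | OCC1=C(C)C[C@@H](O[Si](C)(C)C(C)(C)C)CC1(C)C | intermediate
9 | [(1R,4S,6R)-4-(tert-butyldimethylsilyloxy)-2,2,6-trimethyl-7-oxabicyclo[4.1.0]heptan-1-yl]methanol | OC[C@@]12O[C@]1(C)C[C@@H](O[Si](C)(C)C(C)(C)C)CC2(C)C | intermediate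
10 | (1S,4S,6R)-4-(tert-butyldimethylsilyloxy)-2,2,6-trimethyl-7-oxabicyclo[4.1.0]heptane-1-carbaldehyde | O=C[C@@]12O[C@]1(C)C[C@@H](O[Si](C)(C)C(C)(C)C)CC2(C)C | intermediate
11 | (1R,4S,6R)-4-(tert-butyldimethylsilyloxy)-1-ethynyl-2,2,6-trimethyl-7-oxabicyclo[4.1.0]heptane | C#C[C@@]12O[C@]1(C)C[C@@H](O[Si](C)(C)C(C)(C)C)CC2(C)C | intermediate
12 | but-2-yn-1-ol | CC#CCO | starting material
13 | sodium 2,2-bis(2-methoxyethoxy)-3-methyl-2,5-dihydro-1,2-oxaaluminol-2-uide (cyclic alkenylaluminate) | [Na+].CC1=CCO[Al-]1(OCCOC)OCCOC | intermediate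
14 | (Z)-3-iodobut-2-en-1-ol | C/C(I)=C/CO | intermediate
15 | (Z)-tert-butyl[(3-iodobut-2-en-1-yl)oxy]dimethylsilane | C/C(I)=C/CO[Si](C)(C)C(C)(C)C | intermediate
16 | tert-butyl{[(2Z)-5-[(1R,4S,6R)-4-(tert-butyldimethylsilyloxy)-2,2,6-trimethyl-7-oxabicyclo[4.1.0]heptan-1-yl]-3-methylpent-2-en-4-yn-1-yl]oxy}dimethylsilane | C/C(C#C[C@@]12O[C@]1(C)C[C@@H](O[Si](C)(C)C(C)(C)C)CC2(C)C)=C/CO[Si](C)(C)C(C)(C)C | intermediate
17 | (1R,5S)-5-(tert-butyldimethylsilyloxy)-2-[(3Z)-5-(tert-butyldimethylsilyloxy)-3-methylpenta-1,3-dien-1-ylidene]-1,3,3-trimethylcyclohexan-1-ol, (R) allene axis | C/C(=C/CO[Si](C)(C)C(C)(C)C)C=[C@@]=C1C(C)(C)C[C@H](O[Si](C)(C)C(C)(C)C)C[C@@]1(C)O | intermediate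
18 | (2S,6S,7aR)-6-(tert-butyldimethylsilyloxy)-2-[(2Z)-4-(tert-butyldimethylsilyloxy)but-2-en-2-yl]-4,4,7a-trimethyl-2,4,5,6,7,7a-hexahydro-1-benzofuran | C/C(=C/CO[Si](C)(C)C(C)(C)C)[C@@H]1C=C2C(C)(C)C[C@H](O[Si](C)(C)C(C)(C)C)C[C@@]2(C)O1 | intermediate
19 | (2S,6S,7aR)-2-[(2Z)-4-hydroxybut-2-en-2-yl]-4,4,7a-trimethyl-2,4,5,6,7,7a-hexahydro-1-benzofuran-6-ol | C/C(=C/CO)[C@@H]1C=C2C(C)(C)C[C@H](O)C[C@@]2(C)O1 | intermediate
20 | (2Z)-3-[(2S,6S,7aR)-6-hydroxy-4,4,7a-trimethyl-2,4,5,6,7,7a-hexahydro-1-benzofuran-2-yl]but-2-enal | C/C(=C/C=O)[C@@H]1C=C2C(C)(C)C[C@H](O)C[C@@]2(C)O1 | intermediate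
21 | propargyl alcohol | C#CCO | starting material
22 | (E)-[3-(dimethylalumanyl)-2-methylallyl]oxy(dimethyl)alumane (alkenylalane) | C/C(CO[Al](C)C)=C\[Al](C)C | intermediate
23 | (E)-3-iodo-2-methylprop-2-en-1-ol | OC/C(C)=C/I | intermediate
24 | (E)-3-bromo-1-iodo-2-methylprop-1-ene | BrC/C(C)=C/I | intermediate
25 | diethyl (E)-(3-iodo-2-methylallyl)phosphonate | CCOP(=O)(OCC)C/C(C)=C/I | intermediate
26 | sodium salt of diethyl (E)-(3-iodo-2-methylallyl)phosphonate (carbanion at C1) | [Na+].CCOP(=O)(OCC)[CH-]/C(C)=C/I | intermediate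
27 | (2S,6S,7aR)-2-[(2Z,4E,6E)-7-iodo-6-methylhepta-2,4,6-trien-2-yl]-4,4,7a-trimethyl-2,4,5,6,7,7a-hexahydro-1-benzofuran-6-ol | C/C(=C/C=C/C(C)=C/I)[C@@H]1C=C2C(C)(C)C[C@H](O)C[C@@]2(C)O1 | intermediate
28 | (E)-3-iodo-2-methylprop-2-enal | O=C/C(C)=C/I | intermediate
29 | ethyl (2E,4E)-5-iodo-4-methylpenta-2,4-dienoate | CCOC(=O)/C=C/C(C)=C/I | intermediate
30 | (2E,4E)-5-iodo-4-methylpenta-2,4-dien-1-ol | OC/C=C/C(C)=C/I | intermediate
31 | (E)-1,2-bis(tributylstannyl)ethene | CCCC[Sn](CCCC)(CCCC)/C=C/[Sn](CCCC)(CCCC)CCCC | starting material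
32 | (E)-2-(tributylstannyl)vinyllithium | CCCC[Sn](CCCC)(CCCC)/C=C/[Li] | intermediate
33 | (E)-2-(tributylstannyl)vinylboronic acid pinacol ester | CCCC[Sn](CCCC)(CCCC)/C=C/B1OC(C)(C)C(C)(C)O1 | intermediate
34 | (2S,6S,7aR)-2-[(2Z,4E,6E,8E)-6-methyl-9-(4,4,5,5-tetramethyl-1,3,2-dioxaborolan-2-yl)nona-2,4,6,8-tetraen-2-yl]-4,4,7a-trimethyl-2,4,5,6,7,7a-hexahydro-1-benzofuran-6-ol | C/C(=C/C=C/C(C)=C/C=C/B1OC(C)(C)C(C)(C)O1)[C@@H]1C=C2C(C)(C)C[C@H](O)C[C@@]2(C)O1 | intermediate
35 | (2S,6S,7aR)-2-[(2Z,4E,6E,8E,10E,12E)-14-hydroxy-6,11-dimethyltetradeca-2,4,6,8,10,12-hexaen-2-yl]-4,4,7a-trimethyl-2,4,5,6,7,7a-hexahydro-1-benzofuran-6-ol | C/C(=C/C=C/C(C)=C/C=C/C=C(C)/C=C/CO)[C@@H]1C=C2C(C)(C)C[C@H](O)C[C@@]2(C)O1 | target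

**Step count and risks**

Total steps: 24. Longest linear sequence: 16 (steps 1–9, 12–16, 20 and 24).

The three steps most likely to fail:

1. Step 14. What may go wrong: reversible ionisation of the doubly allylic C8–O bond at the Lewis-acidic gold centre, which would erode the C8 configuration, or diversion of the vinylallene into carbocyclisation. The fallback uses a different ring-forming mode, the epoxide-to-furanoid rearrangement. Setting out from 16, partial hydrogenation of the alkyne over Pd/CaCO3 poisoned with Pb(OAc)2 and quinoline would give the (7Z,9Z)-epoxy diene F1. A trace of acid (pyridinium p-toluenesulfonate, CH2Cl2, 0 °C) would then open the oxirane at C6 and close O5 onto C8. This would give 18 together with the C8 epimer of 18 F2, which would be removed by chromatography. The sequence comes back to the route at 18.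

2. Step 20. What may go wrong: γ-deprotonation of the (Z)-enal by the phosphonate anion at C8–H or the C9 methyl, which would scramble the 9Z bond and the C8 centre. The fallback carries out the olefination before the dihydrofuran exists. Setting out from 11 and 14, Sonogashira coupling would give the epoxy enynol F3, and MnO2 the epoxy (Z)-enynal F4, in which C8 is an sp carbon. Horner–Wadsworth–Emmons reaction with 25 would give the epoxy dienynyl iodide F5, and i-Bu2AlH the allenol trienyl iodide F6. AuCl3 in THF would give the silyl ether of 27 F7, and n-Bu4NF would bring the sequence back to the route at 27.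

3. Step 24. What may go wrong: a slow second coupling that lets the tetraenyl boronate protodeboronate or isomerise, or boron coupling that starts before the tin terminus is consumed. The fallback puts tin on both ends of the ethene and forms the same two bonds in two separate Stille couplings. Setting out from 30 and an excess of 31, a Stille coupling (Pd2(dba)3, AsPh3, DMF) would give the stannyl trienol F8 after chromatography on base-washed silica. A second Stille coupling of F8 with 27 under the same catalyst would come back to the route at 35.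

Further compounds
F1 | step 14 | tert-butyl{[(2Z,4Z)-5-[(1S,4S,6R)-4-(tert-butyldimethylsilyloxy)-2,2,6-trimethyl-7-oxabicyclo[4.1.0]heptan-1-yl]-3-methylpenta-2,4-dien-1-yl]oxy}dimethylsilane | C/C(=C/CO[Si](C)(C)C(C)(C)C)/C=C\[C@@]12O[C@]1(C)C[C@@H](O[Si](C)(C)C(C)(C)C)CC2(C)C
F2 | step 14 | (2R,6S,7aR)-6-(tert-butyldimethylsilyloxy)-2-[(2Z)-4-(tert-butyldimethylsilyloxy)but-2-en-2-yl]-4,4,7a-trimethyl-2,4,5,6,7,7a-hexahydro-1-benzofuran | C/C(=C/CO[Si](C)(C)C(C)(C)C)[C@H]1C=C2C(C)(C)C[C@H](O[Si](C)(C)C(C)(C)C)C[C@@]2(C)O1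
F3 | step 20 | (2Z)-5-[(1R,4S,6R)-4-(tert-butyldimethylsilyloxy)-2,2,6-trimethyl-7-oxabicyclo[4.1.0]heptan-1-yl]-3-methylpent-2-en-4-yn-1-ol | C/C(C#C[C@@]12O[C@]1(C)C[C@@H](O[Si](C)(C)C(C)(C)C)CC2(C)C)=C/CO
F4 | step 20 | (2Z)-5-[(1R,4S,6R)-4-(tert-butyldimethylsilyloxy)-2,2,6-trimethyl-7-oxabicyclo[4.1.0]heptan-1-yl]-3-methylpent-2-en-4-ynal | C/C(C#C[C@@]12O[C@]1(C)C[C@@H](O[Si](C)(C)C(C)(C)C)CC2(C)C)=C/C=O
F5 | step 20 | (1R,4S,6R)-4-(tert-butyldimethylsilyloxy)-1-[(3Z,5E,7E)-8-iodo-3,7-dimethylocta-3,5,7-trien-1-yn-1-yl]-2,2,6-trimethyl-7-oxabicyclo[4.1.0]heptane | C/C(C#C[C@@]12O[C@]1(C)C[C@@H](O[Si](C)(C)C(C)(C)C)CC2(C)C)=C/C=C/C(C)=C/I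
F6 | step 20 | (1R,5S)-5-(tert-butyldimethylsilyloxy)-2-[(3Z,5E,7E)-8-iodo-3,7-dimethylocta-1,3,5,7-tetraen-1-ylidene]-1,3,3-trimethylcyclohexan-1-ol, (R) allene axis | C/C(=C/C=C/C(C)=C/I)C=[C@@]=C1C(C)(C)C[C@H](O[Si](C)(C)C(C)(C)C)C[C@@]1(C)O
F7 | step 20 | (2S,6S,7aR)-6-(tert-butyldimethylsilyloxy)-2-[(2Z,4E,6E)-7-iodo-6-methylhepta-2,4,6-trien-2-yl]-4,4,7a-trimethyl-2,4,5,6,7,7a-hexahydro-1-benzofuran | C/C(=C/C=C/C(C)=C/I)[C@@H]1C=C2C(C)(C)C[C@H](O[Si](C)(C)C(C)(C)C)C[C@@]2(C)O1
F8 | step 24 | (2E,4E,6E)-4-methyl-7-(tributylstannyl)hepta-2,4,6-trien-1-ol | OC/C=C/C(C)=C/C=C/[Sn](CCCC)(CCCC)CCCC
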